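The hydroxyquinone is assembled as a benzene ring and oxidised last. With the ring numbered C1 (C=O beside OH), C2 (OH), C3 (C15 chain), C4 (C=O), C5 (OMe) and C6 (H), C4 lies between the alkylated C3 and the methoxylated C5, and C2 carries oxygen: the substitution pattern a vinylketene–ynol ether benzannulation delivers. One photochemical operation unites a methoxyvinyl diazomethyl ketone (C4, C5, C6, C1) with a triisopropylsiloxyalkyne bearing the Z,Z-dienyl chain (C2, C3), forging C1–C6, C3–C4, C1–C2 and C4–C5 and giving a phenol whose three oxygens are already differentiated. Desilylation and oxidation at the free carbon C1 complete the target.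

Key step: step 7

Assumption: dec-9-ynoic acid, hex-2-yn-1-ol, (3E)-4-methoxybut-3-en-2-one and triisopropylsilyl triflate are taken as purchasable; the ring numbering C1–C6 given above is used throughout.

Step 1
Reactants: 1 dec-9-ynoic acid
Product: 2 methyl dec-9-ynoate
Conditions: MeOH, H2SO4 (cat.), reflux
Reagents that add atoms: methanol, CO
Why: Fischer esterification in excess methanol leaves the terminal alkyne untouched and masks the carboxylate, which would otherwise be O-propargylated in step 3.

Step 2
Reactants: 3 hex-2-yn-1-ol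
Product: 4 1-bromohex-2-yne
Conditions: PBr3, pyridine (cat.), Et2O, 0 °C → rt
Reagents that add atoms: phosphorus tribromide, BrP(Br)Br
Why: Alcohol-to-bromide substitution with PBr3 proceeds by SN2 displacement at the primary propargylic carbon, and the catalytic pyridine limits acid-promoted allene formation.

Step 3
Reactants: 2 methyl dec-9-ynoate; 4 1-bromohex-2-yne
Product: 5 methyl hexadeca-9,12-diynoate
Conditions: CuI, NaI, Cs2CO3, DMF, rt
Reagents that add atoms: none
Why: CuI-promoted, carbonate-mediated coupling of a terminal alkyne with a propargylic halide (copper-mediated sp–sp3 coupling to a skipped diyne) substitutes the primary carbon directly and tolerates the methyl ester.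

Step 4
Reactants: 5 methyl hexadeca-9,12-diynoate
Product: 6 methyl (9Z,12Z)-hexadeca-9,12-dienoate
Conditions: H2 (1 atm), Pd/CaCO3 poisoned with Pb(OAc)2 (Lindlar catalyst), quinoline, EtOAc, rt, stopped after two equivalents of H2
Reagents that add atoms: none
Why: Lindlar semihydrogenation adds H2 syn to each alkyne on the poisoned palladium surface, which sets both Z double bonds, while quinoline and control of hydrogen uptake limit over-reduction.

Step 5
Reactants: 6 methyl (9Z,12Z)-hexadeca-9,12-dienoate; 7 triisopropylsilyl trifluoromethanesulfonate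
Product: 10 triisopropyl[(10Z,13Z)-heptadeca-10,13-dien-1-yn-1-yloxy]silane, via dibromomethyl ketone 8 (not isolated), via lithium ynolate 9 (not isolated)
Conditions: CH2Br2, lithium 2,2,6,6-tetramethylpiperidide (LiTMP, 2.2 equiv), THF, −78 °C; n-BuLi, −78 °C → rt; then 7, −78 → 0 °C
Reagents that add atoms: dibromomethane, BrCBr
Why: Kowalski ester homologation: dibromomethyllithium converts the ester into dibromoketone 8, which after deprotonation and Br–Li exchange rearranges by 1,2-shift of the chain to ynolate 9, and the bulky silyl triflate silylates the ynolate at oxygen.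

Step 6
Reactants: 11 (3E)-4-methoxybut-3-en-2-one
Product: 13 (3E)-1-diazo-4-methoxybut-3-en-2-one, via trifluoroacetyl diketone 12 (not isolated)
Conditions: LiN(SiMe3)2, THF, −78 °C; CF3CO2CH2CF3; then MsN3, Et3N, H2O (1 equiv), MeCN, rt
Reagents that add atoms: methanesulfonyl azide, CS(=O)(=O)N=[N+]=[N-]; 2,2,2-trifluoroethyl trifluoroacetate, O=C(OCC(F)(F)F)C(F)(F)F (its CF3CO group is carried only by 12)
Why: Detrifluoroacetylative diazo transfer: kinetic deprotonation of the methyl group and Claisen-type C-acylation give the activated diketone 12, which accepts the diazo group from the sulfonyl azide (Regitz-type transfer) while the trifluoroacetyl group leaves on the sulfonamide nitrogen.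

Step 7
Reactants: 13 (3E)-1-diazo-4-methoxybut-3-en-2-one; 10 triisopropyl[(10Z,13Z)-heptadeca-10,13-dien-1-yn-1-yloxy]silane
Product: 18 6-methoxy-2-[(8Z,11Z)-pentadeca-8,11-dien-1-yl]-3-[(triisopropylsilyl)oxy]phenol, via methoxyvinylketene 14 (not isolated), via vinylcyclobutenone 15 (not isolated), via dienylketene 16 (not isolated), via cyclohexadienone 17 (not isolated)
Conditions: hν (254 nm, low-pressure Hg lamps, Vycor), degassed ClCH2CH2Cl, rt; then 80 °C
Reagents that add atoms: none
Why: Light expels N2 from 13 and the methoxyvinyl group migrates to the carbene carbon (Wolff rearrangement, bond C1–C6) to give vinylketene 14, whose carbonyl carbon is attacked by the chain-bearing carbon of 10 in a [2+2] cycloaddition (bonds C3–C4 and C1–C2) that gives cyclobutenone 15. Reversible 4π electrocyclic opening of 15 (light or heat) gives dienylketene 16, thermal 6π electrocyclisation (bond C4–C5) gives dienone 17, and enolisation gives phenol 18. The closest known reaction type is the photochemical diazo ketone variant of the Danheiser benzannulation with siloxyalkynes. The benzene ring is closed pericyclically by disrotatory 6π closure, the four-membered ring being only a transient [2+2] adduct, and the sp3 centres of 15 and 17 vanish on aromatisation, so no stereocentre needs control. The selectivity required is the orientation of the [2+2] step, secured by the polarisation of the ynol ether (the carbon remote from oxygen is nucleophilic, the ketene carbonyl carbon electrophilic), which places chain, siloxy and methoxy groups on C3, C2 and C5. The isolated Z,Z-diene does not absorb at 254 nm and is far less nucleophilic than the ynol ether, so it should pass through unchanged.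

Step 8
Reactants: 18 6-methoxy-2-[(8Z,11Z)-pentadeca-8,11-dien-1-yl]-3-[(triisopropylsilyl)oxy]phenol
Product: 19 4-methoxy-2-[(8Z,11Z)-pentadeca-8,11-dien-1-yl]benzene-1,3-diol
Conditions: Bu4NF, AcOH, THF, 0 °C, under argon; used at once
Reagents that add atoms: none
Why: Fluoride-mediated cleavage of the aryl silyl ether is driven by Si–F bond formation, and the acetic acid buffer with exclusion of air keeps the electron-rich resorcinol from oxidising as its phenoxide.

Step 9
Reactants: 19 4-methoxy-2-[(8Z,11Z)-pentadeca-8,11-dien-1-yl]benzene-1,3-diol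
Product: 20 2-hydroxy-5-methoxy-3-[(8Z,11Z)-pentadeca-8,11-dien-1-yl]cyclohexa-2,5-diene-1,4-dione (sorgoleone-360)
Conditions: (KSO3)2NO, KH2PO4 (aq), acetone, rt; then acidification to pH 3
Reagents that add atoms: potassium nitrosodisulfonate, [K+].[K+].[O]N(S(=O)(=O)[O-])S(=O)(=O)[O-]
Why: Teuber oxidation: one equivalent of (KSO3)2NO removes a phenolic hydrogen and a second delivers oxygen to C1, the only unsubstituted carbon ortho or para to the hydroxyls, so oxidation starting from either hydroxyl converges on the same 2-hydroxy-1,4-quinone.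

Compound list
1 | dec-9-ynoic acid | C#CCCCCCCCC(=O)O | starting material
2 | methyl dec-9-ynoate | C#CCCCCCCCC(=O)OC | intermediate
3 | hex-2-yn-1-ol | CCCC#CCO | starting material
4 | 1-bromohex-2-yne | CCCC#CCBr | intermediate
5 | methyl hexadeca-9,12-diynoate | CCCC#CCC#CCCCCCCCC(=O)OC | intermediate
6 | methyl (9Z,12Z)-hexadeca-9,12-dienoate | CCC/C=C\C/C=C\CCCCCCCC(=O)OC | intermediate
7 | triisopropylsilyl trifluoromethanesulfonate | CC(C)[Si](OS(=O)(=O)C(F)(F)F)(C(C)C)C(C)C | starting material
8 | (10Z,13Z)-1,1-dibromoheptadeca-10,13-dien-2-one | CCC/C=C\C/C=C\CCCCCCCC(=O)C(Br)Br | intermediate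
9 | lithium (10Z,13Z)-heptadeca-10,13-dien-1-yn-1-olate | CCC/C=C\C/C=C\CCCCCCCC#C[O-].[Li+] | intermediate
10 | triisopropyl[(10Z,13Z)-heptadeca-10,13-dien-1-yn-1-yloxy]silane | CCC/C=C\C/C=C\CCCCCCCC#CO[Si](C(C)C)(C(C)C)C(C)C | intermediate
11 | (3E)-4-methoxybut-3-en-2-one | CO/C=C/C(C)=O | starting material
12 | (5E)-1,1,1-trifluoro-6-methoxyhex-5-ene-2,4-dione | CO/C=C/C(=O)CC(=O)C(F)(F)F | intermediate
13 | (3E)-1-diazo-4-methoxybut-3-en-2-one | CO/C=C/C(=O)C=[N+]=[N-] | intermediate
14 | (3E)-4-methoxybuta-1,3-dien-1-one | CO/C=C/C=C=O | intermediate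
15 | 4-[(E)-2-methoxyethenyl]-2-[(8Z,11Z)-pentadeca-8,11-dien-1-yl]-3-[(triisopropylsilyl)oxy]cyclobut-2-en-1-one (racemic) | CCC/C=C\C/C=C\CCCCCCCC1=C(O[Si](C(C)C)(C(C)C)C(C)C)C(/C=C/OC)C1=O | intermediate
16 | (3E,5E)-6-methoxy-2-[(8Z,11Z)-pentadeca-8,11-dien-1-yl]-3-[(triisopropylsilyl)oxy]hexa-1,3,5-trien-1-one | CCC/C=C\C/C=C\CCCCCCCC(=C=O)/C(O[Si](C(C)C)(C(C)C)C(C)C)=C\C=C\OC | intermediate
17 | 6-methoxy-2-[(8Z,11Z)-pentadeca-8,11-dien-1-yl]-3-[(triisopropylsilyl)oxy]cyclohexa-2,4-dien-1-one (racemic) | CCC/C=C\C/C=C\CCCCCCCC1=C(O[Si](C(C)C)(C(C)C)C(C)C)C=CC(OC)C1=O | intermediate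
18 | 6-methoxy-2-[(8Z,11Z)-pentadeca-8,11-dien-1-yl]-3-[(triisopropylsilyl)oxy]phenol | CCC/C=C\C/C=C\CCCCCCCc1c(O)c(OC)ccc1O[Si](C(C)C)(C(C)C)C(C)C | intermediate
19 | 4-methoxy-2-[(8Z,11Z)-pentadeca-8,11-dien-1-yl]benzene-1,3-diol | CCC/C=C\C/C=C\CCCCCCCc1c(O)ccc(OC)c1O | intermediate
20 | 2-hydroxy-5-methoxy-3-[(8Z,11Z)-pentadeca-8,11-dien-1-yl]cyclohexa-2,5-diene-1,4-dione (sorgoleone-360) | CCC/C=C\C/C=C\CCCCCCCC1=C(O)C(=O)C=C(OC)C1=O | target

Total step count: 9. Longest linear sequence: 7 steps (steps 1, 3, 4, 5, 7, 8, 9; the branch through step 2 is equally long).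

Steps most likely to fail

Step 7. The photogenerated ketene may be trapped inefficiently (dimerisation, or photodegradation of the siloxyalkyne or of the aromatic product on long irradiation), and the aromatic product could sensitise Z to E isomerisation of the diene. The fallback generates the same ketene thermally and sets out from siloxyalkyne 10. Purchasable (2E)-4-methoxybut-2-enoic acid would be converted with (COCl)2 and catalytic DMF in CH2Cl2 into (2E)-4-methoxybut-2-enoyl chloride F1. Slow addition of this acid chloride to 10 and Et3N in toluene at rt should cause 1,4-dehydrochlorination to vinylketene 14 in the dark. The [2+2] adduct 15 then forms thermally, and heating to 80–110 °C should carry it through 16 and 17, so the route is rejoined at phenol 18.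

Step 5. During the warm alkyllithium phase the doubly allylic CH2 may be deprotonated, moving the Z,Z-diene into conjugation; the rearrangement may also stall, or the ynolate may silylate at carbon. The fallback reaches the ynolate by oxidation of an acetylide instead of a carbenoid rearrangement and sets out from ester 6. Reduction with i-Bu2AlH in CH2Cl2 at −78 °C should give (9Z,12Z)-hexadeca-9,12-dienal F2. Ohira–Bestmann homologation (dimethyl (1-diazo-2-oxopropyl)phosphonate, K2CO3, MeOH, rt) should give (10Z,13Z)-heptadeca-10,13-dien-1-yne F3. Deprotonation with LiN(SiMe3)2 in THF at −78 °C and oxidation with LiOOt-Bu (from t-BuOOH and LiN(SiMe3)2, −78 → 0 °C) should give lithium ynolate 9 without any excess alkyllithium. Silylation with 7 at −78 °C rejoins the route at siloxyalkyne 10.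

Step 9. With two free hydroxyls, oxidative attack may occur at the methoxy-bearing carbon C5 with loss of methanol, and the very electron-rich resorcinol may over-oxidise or couple oxidatively. The fallback reverses the order of the last two operations and sets out from phenol 18, in which only the C4 hydroxyl is free and its para carbon C1 is the sole open site. Oxidation with (KSO3)2NO under phase transfer (Bu4NHSO4, CH2Cl2, aqueous KH2PO4) should give 5-methoxy-3-[(8Z,11Z)-pentadeca-8,11-dien-1-yl]-2-[(triisopropylsilyl)oxy]cyclohexa-2,5-diene-1,4-dione F4. Hydrolysis of this vinylogous silyl ester with 1 M HCl in THF at rt then rejoins the route at target 20.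

Further compounds
F1 | step 7 | (2E)-4-methoxybut-2-enoyl chloride | COC/C=C/C(=O)Cl
F2 | step 5 | (9Z,12Z)-hexadeca-9,12-dienal | CCC/C=C\C/C=C\CCCCCCCC=O
F3 | step 5 | (10Z,13Z)-heptadeca-10,13-dien-1-yne | CCC/C=C\C/C=C\CCCCCCCC#C
F4 | step 9 | 5-methoxy-3-[(8Z,11Z)-pentadeca-8,11-dien-1-yl]-2-[(triisopropylsilyl)oxy]cyclohexa-2,5-diene-1,4-dione | CCC/C=C\C/C=C\CCCCCCCC1=C(O[Si](C(C)C)(C(C)C)C(C)C)C(=O)C=C(OC)C1=O
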